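## Analysis of the target

The target is a germacrane-type sesquiterpenoid diester. Locants used throughout: C1 ether CH, C2 and C3 ring CH2, C4 methyl-bearing ether carbon, C5=C6 exocyclic enol-lactone alkene, C7=C11 butenolide alkene, C8 angelate carbinol, C9 CH2, C10 tertiary carbinol, C12 lactone carbonyl, C13 acetoxymethyl carbon, C14 and C15 the methyl groups on C10 and C4. A ten-membered carbocycle (C1 to C10) is bridged by one oxygen between C1 and C4 (a tetrahydrofuran) and carries at C6/C7 a butenolide whose ring oxygen sits on C6. There are four stereocentres, C1 (S), C4 (S, quaternary), C8 (S) and C10 (R, fully substituted). C1 and C10 are vicinal, the C8 and C10 oxygens are 1,3-syn along the chain C7–C8–C9–C10–C1, and the bridge is of the trans type, with C10 on C1 and C5 on C4 on opposite faces of the tetrahydrofuran. The sensitive groups are the cross-conjugated alkylidene butenolide (opened by base, ionised by acid at the allylic tertiary C4–O bond), the allylic C13 acetate, the angelate (which isomerises to the tiglate under nucleophilic or acid catalysis) and the free tertiary C10 hydroxyl. The synthesis is hard because a medium ring must be closed against a one-atom trans bridge and a planar C5–C6–C7–C11–C12 unit, two stereocentres are fully substituted, and three oxygens must be told apart at the end. The plan rests on the fact that the C1–O–C4 bridge spans exactly the C2–C3 bond. On the C1 epimer, where C10 and C5 are cis, a longer O–Si–O bridge gives an unstrained bicycle in which C2–C3 can be made by metathesis of two vinyl groups, and a single inversion at C1 by the C4 oxygen then gives the trans ether. The butenolide is carried as a furan (C6, C7, C11, C12).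

## Retrosynthetic reasoning

**40 to 36.** The enol lactone is not disconnected but traced back by functional-group change. The C5=C6 bond comes from dehydration of hydroxybutenolide 38, and 38 from photooxygenation of the 2,3,4-trisubstituted furan 36. The furan has its only ring hydrogen on C12, so the carbonyl must end on C12 and the hydroxyl on C6, and no silyl group is needed on C12. The furan keeps C12 and C13 at their final oxidation pattern through all basic and organometallic steps.

**36 to 33.** The angelate and the acetate are removed to triol 34: primary C13 is acetylated first, the hindered secondary C8 is then acylated, and the tertiary C10 hydroxyl needs no protection. Triol 34 comes from ether 33 by one fluoride treatment. For this reason C10 is carried as a fluoride-labile SEM acetal and not as an acid-labile acetal, since acid would endanger the furylic C8–O bond before the oxidation and the enol lactone after it.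

**33 to 31.** The C1–O bond of the bridge is cut. In the forward direction the C4 oxygen displaces a C1 mesylate (32) with inversion. The cut is made at C1 and not at C4 because C4 is quaternary and cannot undergo backside substitution. The gain is that the strained trans bridge is formed last, on a ring that already exists. The C10 oxygen must be blocked, or it would form the epoxide.

**31 to 29.** Diol 31 comes from the saturated silaketal 30 by fluoride cleavage, and 30 from alkene 29 by diimide reduction. The C2=C3 alkene is only a construction aid.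

**29 to 28.** The C2=C3 bond is cut. This is the key disconnection: both ends carry an oxygen that can be tied to one silicon, so the two vinyl groups of the eleven-membered silaketal 28 are held four atoms apart. Ring-closing metathesis then closes the seven-membered siladioxepine and the ten-membered carbocycle with one bond. C1 must be the epimer of the target so that the silicon-bridged bicycle is of the relaxed cis type.

**28 to 25 and 26.** The two Si–O bonds are cut, giving diene diol 25 and the silane 26. The furan holds the C5 and C8 arms ortho to each other, which shortens the distance the tether has to span.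

**25 to 22.** The C1–C2 bond is cut: a vinyl nucleophile adds to aldehyde 24 under chelation by the C10 acetal oxygen, which gives the required (1R) epimer. Aldehyde 24 comes from diol 23 and this from the fully silylated 22. The primary C1 and the tertiary C4 silyl ethers are chosen so that one mild acid step frees both.

**22 to 11 and 18.** C8 is set by reagent-controlled reduction of aryl ketone 20, and the C7–C8 bond is cut to the furyllithium from bromide 11 and Weinreb amide 18. This is the convergent union of the two chiral fragments.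

**11 to 1 and 5.** The C4 vinyl group comes from aldehyde 9 by methylenation, and 9 from diol 8. The C5–C6 bond is cut to the lithiated bromofuran 4 and epoxide 6, so C4 comes unchanged from 5. The bromine in 4 directs the deprotonation to C6 and later becomes the C7 nucleophile. Compound 4 is made from 1 by one bromine–lithium exchange and formylation.

**18 to 12.** Compound 12 supplies C8, C9, C10 with C14, and C1, with C10 already correct. The two carboxyl groups are told apart by hydroxyl-directed reduction of the C1 ester of 13 and lactonisation to 15; acetal formation (16), aminolysis (17) and silylation give 18.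

## Alternatives that were turned down

**Alternative 1:** The ether is disconnected at C4–O together with the C5 oxygen, back to an acyclic chain with a C1 alcohol and an (E)-C4=C5 alkene. In the forward key step Re2O7 with 2,6-lutidine forms a perrhenate ester of the C1 alcohol, which adds both oxygens syn across the alkene to give the trans-tetrahydrofuran A1 with quaternary C4 and a C5 carbinol. In its favour, the trans-2,5 relationship and the quaternary C4 come from one stereospecific step on a cheap terpene chain, with no substitution at the hindered C1. On this point it is stronger than the chosen plan, which needs an inversion at a neopentyl-type carbon. Against it, the ten-membered ring must then be closed around an existing trans bridge, which is the strained closure that the silicon bridge avoids. Both C6–C7 and C8–C9 and the whole butenolide remain to be made, and the C5 hydroxyl of A1 is at the wrong oxidation pattern for the C5=C6 enol lactone. The chosen strategy offers a ring closure on a relaxed bicycle and a butenolide already encoded in the furan.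

**Alternative 2:** The ten-membered ring is disconnected at C8–C9 and traced to a six-membered 1,2-dialkenyl cyclohexanol, the precursor of A2. In the forward key step the potassium alkoxide (KH, 18-crown-6) undergoes an anionic oxy-Cope rearrangement that forms C8–C9, breaks C1–C6 and gives the (E)-cyclodecenone A2. In its favour, this is the most dependable way to a ten-membered carbocycle, it is short, and the precursor is a chiral-pool cyclohexanol. On ring construction it is stronger than a transannular metathesis. Against it, A2 has no ether bridge and no oxygen at C1, C8 or C10 (C8 is a silyl group that must be oxidised in the presence of the C1=C10 alkene). C1 and C10 would have to be set by transannular reactions on a mobile ring, so the cis or trans sense of the bridge is not predictable. The butenolide must be annulated at C6/C7 with regiocontrolled enolisation. The chosen strategy fixes all four stereocentres before ring closure and brings the lactone carbons at the right oxidation level.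

**Alternative 3:** The C7–C8 bond is disconnected by a ring contraction, back to a thirteen-membered cyclic allyl ether (C8–O–C13) that already contains the tetrahydrofuran, the precursor of A3. In the forward key step tin–lithium exchange with n-BuLi at the C8 α-alkoxystannane triggers a [2,3]-Wittig–Still shift, which forms C7–C8, breaks O–C13, moves the alkene to C11=C13 and gives A3 with a free C8 hydroxyl. In its favour, a larger and easier ring is closed first, the contraction is concerted, the C8 hydroxyl comes out free and differentiated, and no late etherification is needed. On these points it is as strong or stronger. Against it, A3 has an exocyclic C11=C13 methylene, C12 at the alcohol level and C6 as a silyl ether. Reaching the C7=C11 butenolide with a C13 acetate therefore needs an allylic transposition and several oxidations on the sensitive bicycle. The macrocyclic stannane is a long linear precursor, and the shift must pass a transition state across the trans bridge, with the [1,2]-shift as competitor. The chosen strategy is more convergent (three fragments) and needs no redox correction of the lactone.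

Key step: step 20

## Route

Remark: TBS = tert-butyldimethylsilyl, TBDPS = tert-butyldiphenylsilyl, TES = triethylsilyl, TMS = trimethylsilyl, SEM = 2-(trimethylsilyl)ethoxymethyl, Ms = methanesulfonyl. Compounds 37, 38 and 39 form as C6 epimers that converge in step 29.

Step 1
Reactants: 1 3,4-dibromofuran
Product: 3 (4-bromofuran-3-yl)methanol, via 4-bromofuran-3-carbaldehyde 2 (not isolated)
Conditions: n-BuLi (1.0 equiv), Et2O, −78 °C; DMF, −78 °C to 0 °C; then MeOH, NaBH4, 0 °C
Reagents that add atoms: N,N-dimethylformamide, CN(C)C=O
Why: Bromine–lithium exchange stops after one bromine at −78 °C; formylation with DMF and reduction of 2 in the same flask give the C13 hydroxymethyl group next to the remaining bromine.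

Step 2
Reactants: 3 (4-bromofuran-3-yl)methanol
Product: 4 [(4-bromofuran-3-yl)methoxy](tert-butyl)diphenylsilane
Conditions: TBDPSCl, imidazole, DMF, rt
Reagents that add atoms: tert-butyl(chloro)diphenylsilane, CC(C)(C)[Si](Cl)(c1ccccc1)c1ccccc1
Why: Standard silylation of a primary alcohol; the TBDPS ether should survive LiN(iPr)2, t-BuLi, aqueous acetic acid and buffered HF and migrates from oxygen to carbon only slowly.

Step 3
Reactants: 5 (S)-2-methylglycidol
Product: 6 triethyl{[(2R)-2-methyloxiran-2-yl]methoxy}silane
Conditions: TESCl, imidazole, CH2Cl2, 0 °C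
Reagents that add atoms: chlorotriethylsilane, CC[Si](Cl)(CC)CC
Why: Silylation of the primary alcohol; the stereocentre is untouched and the descriptor changes from S to R only through the priority rules.

Step 4
Reactants: 4 [(4-bromofuran-3-yl)methoxy](tert-butyl)diphenylsilane; 6 triethyl{[(2R)-2-methyloxiran-2-yl]methoxy}silane
Product: 8 (2R)-3-[3-bromo-4-(TBDPS-oxymethyl)furan-2-yl]-2-methylpropane-1,2-diol, via C3 triethylsilyl ether 7 (not isolated)
Conditions: LiN(iPr)2, THF, −78 °C; BF3·OEt2, then 6, −78 °C; then AcOH/THF/H2O, rt
Reagents that add atoms: none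
Why: LiN(iPr)2 removes the acidic ring proton next to bromine, and the 2-furyllithium opens the BF3-activated epoxide at its CH2 terminus (C5–C6 bond), so the C4 configuration of 5 is kept; aqueous acetic acid then cleaves the primary TES ether of 7 but not the TBDPS ether.

Step 5
Reactants: 8 (2R)-3-[3-bromo-4-(TBDPS-oxymethyl)furan-2-yl]-2-methylpropane-1,2-diol
Product: 9 (2R)-3-[3-bromo-4-(TBDPS-oxymethyl)furan-2-yl]-2-hydroxy-2-methylpropanal
Conditions: SO3·pyridine, DMSO, iPr2NEt, CH2Cl2, 0 °C
Reagents that add atoms: none
Why: Parikh–Doering oxidation; only the primary alcohol can be oxidised, and the non-acidic conditions should avoid α-ketol rearrangement of the hydroxy aldehyde, which is used crude.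

Step 6
Reactants: 9 (2R)-3-[3-bromo-4-(TBDPS-oxymethyl)furan-2-yl]-2-hydroxy-2-methylpropanal
Product: 10 (2R)-1-[3-bromo-4-(TBDPS-oxymethyl)furan-2-yl]-2-methylbut-3-en-2-ol
Conditions: Ph3PCH3Br, KN(SiMe3)2, THF, 0 °C; then 9, −78 °C to 0 °C
Reagents that add atoms: methyltriphenylphosphonium bromide, C[P+](c1ccccc1)(c1ccccc1)c1ccccc1.[Br-]
Why: Wittig methylenation with excess ylide, which tolerates the tertiary hydroxyl as its alkoxide; the quaternary C4 cannot epimerise.

Step 7
Reactants: 10 (2R)-1-[3-bromo-4-(TBDPS-oxymethyl)furan-2-yl]-2-methylbut-3-en-2-ol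
Product: 11 trimethylsilyl ether of 10
Conditions: TMSCl, imidazole, DMF, rt
Reagents that add atoms: chlorotrimethylsilane, C[Si](C)(C)Cl
Why: Silylation of the tertiary alcohol; the TMS ether prevents alkoxide and hemiketal formation in steps 13 to 15 and leaves together with the C1 TES group in step 16.

Step 8
Reactants: 12 (R)-citramalic acid
Product: 13 dimethyl (2R)-2-hydroxy-2-methylbutanedioate
Conditions: MeOH, HCl (cat.), rt
Reagents that add atoms: methanol, CO
Why: Fischer esterification of both carboxyl groups; mild acid at room temperature should not dehydrate the tertiary alcohol.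

Step 9
Reactants: 13 dimethyl (2R)-2-hydroxy-2-methylbutanedioate
Product: 15 (4R)-4-hydroxy-4-methyloxolan-2-one, via diol ester 14 (not isolated)
Conditions: BH3·SMe2, NaBH4 (5 mol%), THF, 0 °C to rt; MeOH; then TsOH (cat.), CH2Cl2, rt
Reagents that add atoms: none
Why: Hydroxyl-directed chemoselective borane reduction: the alkoxyborane of the tertiary hydroxyl delivers hydride to the neighbouring C1 ester through a five-membered chelate and leaves the C8 ester; acid then lactonises 14, which masks the C1 hydroxyl and activates C8.

Step 10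
Reactants: 15 (4R)-4-hydroxy-4-methyloxolan-2-one
Product: 16 (4R)-4-methyl-4-(SEM-oxy)oxolan-2-one
Conditions: SEMCl, iPr2NEt, n-Bu4NI (cat.), CH2Cl2, 40 °C
Reagents that add atoms: 2-(trimethylsilyl)ethoxymethyl chloride, C[Si](C)(C)CCOCCl
Why: Alkylation of the tertiary alcohol by the iodide-activated chloromethyl ether; the SEM acetal chelates in step 18, blocks the C10 oxygen in step 24 and leaves with fluoride.

Step 11
Reactants: 16 (4R)-4-methyl-4-(SEM-oxy)oxolan-2-one
Product: 17 (3R)-4-hydroxy-N-methoxy-N,3-dimethyl-3-(SEM-oxy)butanamide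
Conditions: MeNHOMe·HCl, i-PrMgCl, THF, −20 °C to 0 °C
Reagents that add atoms: N,O-dimethylhydroxylamine hydrochloride, CNOC.Cl
Why: Weinreb aminolysis of the lactone by the magnesium amide, which is not Lewis acidic enough to cleave the acetal.

Step 12
Reactants: 17 (3R)-4-hydroxy-N-methoxy-N,3-dimethyl-3-(SEM-oxy)butanamide
Product: 18 (3R)-N-methoxy-N,3-dimethyl-4-(triethylsilyloxy)-3-(SEM-oxy)butanamide
Conditions: TESCl, imidazole, CH2Cl2, 0 °C
Reagents that add atoms: chlorotriethylsilane, CC[Si](Cl)(CC)CC
Why: Silylation of the primary alcohol, done at once on crude 17 so that it cannot close back to the lactone.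

Step 13
Reactants: 11 trimethylsilyl ether of 10; 18 (3R)-N-methoxy-N,3-dimethyl-4-(triethylsilyloxy)-3-(SEM-oxy)butanamide
Product: 20 (4R,10R)-C8 furyl ketone, via 3-furyllithium 19 (not isolated)
Conditions: t-BuLi (2.2 equiv), Et2O, −78 °C; then 18, −78 °C to −40 °C; aq. NH4Cl
Reagents that add atoms: none
Why: Bromine–lithium exchange gives 19, which adds to the Weinreb amide to a chelated tetrahedral intermediate that collapses to the ketone only on work-up, so a second addition is excluded; Et2O at −78 °C should suppress 1,4 migration of the neighbouring C13 silyl group from oxygen to carbon.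

Step 14
Reactants: 20 (4R,10R)-C8 furyl ketone
Product: 21 (4R,8S,10R)-C8 alcohol
Conditions: (R)-2-methyl-CBS-oxazaborolidine, catecholborane, toluene, −78 °C to −40 °C
Reagents that add atoms: none
Why: Corey–Bakshi–Shibata reduction: the di-ortho-substituted furyl group is the large and the C9 methylene the small substituent, so the (R)-catalyst should give the (8S)-alcohol as with aryl alkyl ketones; catecholborane is used because it does not hydroborate the C4 vinyl group.

Step 15
Reactants: 21 (4R,8S,10R)-C8 alcohol
Product: 22 (4R,8S,10R)-C8 TBS ether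
Conditions: TBSOTf, 2,6-lutidine, CH2Cl2, −78 °C
Reagents that add atoms: tert-butyldimethylsilyl trifluoromethanesulfonate, CC(C)(C)[Si](C)(C)OS(=O)(=O)C(F)(F)F
Why: Silylation of the hindered secondary furylic alcohol with the reactive silyl triflate at low temperature, which the SEM acetal and the other silyl ethers tolerate.

Step 16
Reactants: 22 (4R,8S,10R)-C8 TBS ether
Product: 23 (4R,8S,10R)-C1,C4-diol
Conditions: PPTS (cat.), MeOH/CH2Cl2, 0 °C to rt
Reagents that add atoms: none
Why: Mild acid methanolysis removes the primary TES and the tertiary TMS ether much faster than the secondary TBS and primary TBDPS ethers, and PPTS is too weak to ionise the furylic C8–O bond.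

Step 17
Reactants: 23 (4R,8S,10R)-C1,C4-diol
Product: 24 (4R,8S,10R)-C1 aldehyde
Conditions: Dess–Martin periodinane, NaHCO3, CH2Cl2, 0 °C to rt
Reagents that add atoms: none
Why: Dess–Martin oxidation of the primary alcohol; the tertiary C4 hydroxyl cannot be oxidised and the aldehyde has no α-hydrogen to epimerise.

Step 18
Reactants: 24 (4R,8S,10R)-C1 aldehyde
Product: 25 (1R,4R,8S,10R)-diene diol
Conditions: MgBr2·OEt2, CH2Cl2, −78 °C; CH2=CHMgBr (THF), −78 °C
Reagents that add atoms: vinylmagnesium bromide, C=C[Mg]Br
Why: Chelation-controlled Grignard addition (Cram chelate): magnesium binds the aldehyde oxygen and the C10 acetal oxygen in a five-membered ring and the vinyl group attacks from the face of the C14 methyl group, which is smaller than the C9 chain, giving the (1R)-alcohol; one equivalent of reagent is consumed by the C4 hydroxyl.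

Step 19
Reactants: 25 (1R,4R,8S,10R)-diene diol; 26 dichlorodiisopropylsilane
Product: 28 (1R,4R,8S,10R)-eleven-membered diisopropylsilaketal diene, via C1 chlorodiisopropylsilyl ether 27 (not isolated)
Conditions: 26 (3 equiv), imidazole, CH2Cl2, 0 °C to rt; filter, evaporate excess 26; then KN(SiMe3)2, THF (0.002 M), −78 °C to rt
Reagents that add atoms: none
Why: Stepwise silaketal formation: only the secondary C1 hydroxyl is silylated by 26 under imidazole, and after removal of excess 26 the potassium alkoxide of C4 closes the eleven-membered ring by substitution at silicon under high dilution; a chlorosilane, unlike a silyl triflate, does not attack the neighbouring SEM acetal.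

Step 20
Reactants: 28 (1R,4R,8S,10R)-eleven-membered diisopropylsilaketal diene
Product: 29 (1R,2Z,4R,8S,10R)-silaketal-bridged cyclodecene
Conditions: RuCl2(=CHPh)(PCy3)(H2IMes) (second-generation Grubbs catalyst, 10–15 mol%), toluene (0.002 M), 80 °C, argon stream
Reagents that add atoms: none
Why: Ring-closing alkene metathesis: the ruthenium benzylidene exchanges onto the less hindered C1 vinyl group, and the new alkylidene reacts with the C4 vinyl group through a ruthenacyclobutane, forming C2=C3 and releasing ethene, whose removal makes the step irreversible. The closest known reaction type is the silicon-tethered ring-closing metathesis of bis-allylic silaketals to 4,7-dihydro-1,3,2-dioxasilepines, run here across an existing eleven-membered ring. The seven-membered siladioxepine (C1, C2, C3, C4, O, Si, O) closes as an ordinary tethered seven-ring closure. The ten-membered carbocycle (C1 to C10) closes through the same bond as a transannular contraction of the eleven-membered silaketal, so no separate medium-ring cyclisation is needed; the long Si–O bonds and wide Si–O–C angles give a relaxed cis-bridged bicycle with C10 and C5 on the same face. No stereocentre is formed, and the alkene can only be (Z) in a seven-membered ring. The step needs chemoselectivity for the two monosubstituted alkenes and ring closure over intermolecular metathesis: the furan and all other groups are inert to the carbene, and high dilution together with the preorganisation by the macrocyclic silaketal should favour ring closure.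

Step 21
Reactants: 29 (1R,2Z,4R,8S,10R)-silaketal-bridged cyclodecene
Product: 30 (1R,4S,8S,10R)-silaketal-bridged cyclodecane
Conditions: 2-nitrobenzenesulfonylhydrazide, Et3N, CH2Cl2, rt
Reagents that add atoms: none
Why: Diimide reduction: concerted syn transfer of two hydrogens to the cis-disubstituted alkene, which leaves the aromatic furan and the furylic C–O bonds alone, unlike hydrogenation over a metal; the C4 descriptor changes from R to S only through the priority rules.

Step 22
Reactants: 30 (1R,4S,8S,10R)-silaketal-bridged cyclodecane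
Product: 31 (1R,4S,8S,10R)-1,4-diol
Conditions: HF·pyridine, pyridine, THF, 0 °C
Reagents that add atoms: none
Why: Fluoride cleavage of the dialkoxysilane, whose silicon with two oxygens is far more electrophilic than that of the TBS and TBDPS ethers; the pyridine buffer keeps the furylic C8 ether from ionising.

Step 23
Reactants: 31 (1R,4S,8S,10R)-1,4-diol
Product: 32 (1R,4S,8S,10R)-C1 mesylate
Conditions: MsCl (1.2 equiv), Et3N, CH2Cl2, −20 °C
Reagents that add atoms: methanesulfonyl chloride, CS(=O)(=O)Cl
Why: Selective sulfonylation of the secondary alcohol; the tertiary C4 hydroxyl is too hindered to react at −20 °C with a small excess of reagent.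

Step 24
Reactants: 32 (1R,4S,8S,10R)-C1 mesylate
Product: 33 (1S,4S,8S,10R)-1,4-epoxy furanogermacrane
Conditions: KN(SiMe3)2, THF, −78 °C to rt
Reagents that add atoms: none
Why: Intramolecular Williamson etherification (5-exo-tet): the C4 alkoxide displaces the C1 mesylate from the back, which inverts C1 from R to S and gives the trans-bridged tetrahydrofuran; the C10 oxygen is an acetal and cannot form the competing epoxide.

Step 25
Reactants: 33 (1S,4S,8S,10R)-1,4-epoxy furanogermacrane
Product: 34 (1S,4S,8S,10R)-8,10,13-triol
Conditions: n-Bu4NF (excess), DMPU, 4 Å molecular sieves, 80 °C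
Reagents that add atoms: none
Why: Fluoride cleaves both silyl ethers and, by attack at silicon and fragmentation to ethene and formaldehyde, the SEM acetal; no acid is used, so the furylic C8–O bond is safe.

Step 26
Reactants: 34 (1S,4S,8S,10R)-8,10,13-triol
Product: 35 (1S,4S,8S,10R)-13-acetate
Conditions: Ac2O (1.1 equiv), 2,4,6-collidine, CH2Cl2, −20 °C to 0 °C
Reagents that add atoms: acetic anhydride, CC(=O)OC(C)=O
Why: Selective acetylation of the primary alcohol at low temperature with a weak base; the hindered secondary C8 and the tertiary C10 hydroxyl should not react.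

Step 27
Reactants: 35 (1S,4S,8S,10R)-13-acetate
Product: 36 (1S,4S,8S,10R)-8-angelate 13-acetate
Conditions: angelic acid, 2,4,6-trichlorobenzoyl chloride, Et3N, toluene, rt; then 35, 80 °C
Reagents that add atoms: angelic acid, C/C=C(/C)C(=O)O
Why: Yamaguchi-type esterification through the mixed anhydride without a nucleophilic catalyst, so that no conjugate addition–elimination turns the angelate into the tiglate; the tertiary C10 hydroxyl is not acylated.

Step 28
Reactants: 36 (1S,4S,8S,10R)-8-angelate 13-acetate
Product: 38 (1S,4S,8S,10R)-6-hydroxybutenolide, via furan 6,12-endoperoxide 37 (not isolated)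
Conditions: O2, visible light, tetraphenylporphyrin (cat.), iPr2NEt, CH2Cl2, −78 °C
Reagents that add atoms: dioxygen, O=O
Why: [4+2] cycloaddition of singlet oxygen across C6 and C12 gives 37, and the hindered amine removes its only bridgehead hydrogen (on C12) in a Kornblum–DeLaMare-type fragmentation that puts the carbonyl on C12 and the hydroxyl on C6; the electron-poor angelate alkene should not react at −78 °C.

Step 29
Reactants: 38 (1S,4S,8S,10R)-6-hydroxybutenolide
Product: 40 target CNP0162854.1, via C6 mesylate 39 (not isolated)
Conditions: MsCl (1.2 equiv), Et3N, CH2Cl2, −40 °C to 0 °C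
Reagents that add atoms: none
Why: Dehydration of a γ-hydroxybutenolide: sulfonylation of the pseudo-acid oxygen, loss of methanesulfonate from C6 and removal of a C5 proton by Et3N give the enol lactone; C4 and C7 must be cis on the new alkene because both lie in the ten-membered ring, which fixes the (5E) geometry, and the hindered tertiary C10 hydroxyl should react much more slowly than the ionised pseudo-acid at −40 °C.

## Compound list

1 | 3,4-dibromofuran | Brc1cocc1Br | starting material
2 | 4-bromofuran-3-carbaldehyde | O=Cc1cocc1Br | intermediate (not isolated)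
3 | (4-bromofuran-3-yl)methanol | OCc1cocc1Br | intermediate
4 | [(4-bromofuran-3-yl)methoxy](tert-butyl)diphenylsilane | CC(C)(C)[Si](OCc1cocc1Br)(c1ccccc1)c1ccccc1 | intermediate
5 | (S)-2-methylglycidol | OC[C@@]1(C)CO1 | starting material
6 | triethyl{[(2R)-2-methyloxiran-2-yl]methoxy}silane | CC[Si](CC)(CC)OC[C@@]1(C)CO1 | intermediate
7 | (2R)-1-[3-bromo-4-(TBDPS-oxymethyl)furan-2-yl]-2-methyl-3-(triethylsilyloxy)propan-2-ol | CC[Si](CC)(CC)OC[C@@](O)(C)Cc1occ(CO[Si](c2ccccc2)(c2ccccc2)C(C)(C)C)c1Br | intermediate (not isolated)
8 | (2R)-3-[3-bromo-4-(TBDPS-oxymethyl)furan-2-yl]-2-methylpropane-1,2-diol | OC[C@@](O)(C)Cc1occ(CO[Si](c2ccccc2)(c2ccccc2)C(C)(C)C)c1Br | intermediate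
9 | (2R)-3-[3-bromo-4-(TBDPS-oxymethyl)furan-2-yl]-2-hydroxy-2-methylpropanal | O=C[C@@](O)(C)Cc1occ(CO[Si](c2ccccc2)(c2ccccc2)C(C)(C)C)c1Br | intermediate
10 | (2R)-1-[3-bromo-4-(TBDPS-oxymethyl)furan-2-yl]-2-methylbut-3-en-2-ol | C=C[C@@](O)(C)Cc1occ(CO[Si](c2ccccc2)(c2ccccc2)C(C)(C)C)c1Br | intermediate
11 | trimethylsilyl ether of 10 | C=C[C@@](O[Si](C)(C)C)(C)Cc1occ(CO[Si](c2ccccc2)(c2ccccc2)C(C)(C)C)c1Br | intermediate
12 | (R)-citramalic acid | OC(=O)C[C@@](C)(O)C(=O)O | starting material
13 | dimethyl (2R)-2-hydroxy-2-methylbutanedioate | COC(=O)C[C@@](C)(O)C(=O)OC | intermediate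
14 | methyl (3R)-3,4-dihydroxy-3-methylbutanoate | COC(=O)C[C@@](C)(O)CO | intermediate (not isolated)
15 | (4R)-4-hydroxy-4-methyloxolan-2-one | O=C1C[C@@](C)(O)CO1 | intermediate
16 | (4R)-4-methyl-4-(SEM-oxy)oxolan-2-one | O=C1C[C@@](C)(OCOCC[Si](C)(C)C)CO1 | intermediate
17 | (3R)-4-hydroxy-N-methoxy-N,3-dimethyl-3-(SEM-oxy)butanamide | CON(C)C(=O)C[C@@](C)(OCOCC[Si](C)(C)C)CO | intermediate
18 | (3R)-N-methoxy-N,3-dimethyl-4-(triethylsilyloxy)-3-(SEM-oxy)butanamide | CON(C)C(=O)C[C@@](C)(OCOCC[Si](C)(C)C)CO[Si](CC)(CC)CC | intermediate
19 | 3-furyllithium from 11 (lithium in place of bromine) | C=C[C@@](O[Si](C)(C)C)(C)Cc1occ(CO[Si](c2ccccc2)(c2ccccc2)C(C)(C)C)c1[Li] | intermediate (not isolated)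
20 | (4R,10R)-C8 furyl ketone: furan with the C5/C4(OTMS)(Me)-vinyl chain on C6, the C8(=O)-C9H2-C10(Me)(OSEM)-C1H2OTES chain on C7 and CH2OTBDPS on C11 | C=C[C@@](O[Si](C)(C)C)(C)Cc1occ(CO[Si](c2ccccc2)(c2ccccc2)C(C)(C)C)c1C(=O)C[C@@](C)(OCOCC[Si](C)(C)C)CO[Si](CC)(CC)CC | intermediate
21 | (4R,8S,10R)-C8 alcohol of 20 | C=C[C@@](O[Si](C)(C)C)(C)Cc1occ(CO[Si](c2ccccc2)(c2ccccc2)C(C)(C)C)c1[C@@H](O)C[C@@](C)(OCOCC[Si](C)(C)C)CO[Si](CC)(CC)CC | intermediate
22 | (4R,8S,10R)-C8 TBS ether of 21 | C=C[C@@](O[Si](C)(C)C)(C)Cc1occ(CO[Si](c2ccccc2)(c2ccccc2)C(C)(C)C)c1[C@@H](O[Si](C)(C)C(C)(C)C)C[C@@](C)(OCOCC[Si](C)(C)C)CO[Si](CC)(CC)CC | intermediate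
23 | (4R,8S,10R)-C1,C4-diol: C1 primary alcohol, C4 tertiary allylic alcohol, C8 OTBS, C10 OSEM, C13 OTBDPS | C=C[C@@](O)(C)Cc1occ(CO[Si](c2ccccc2)(c2ccccc2)C(C)(C)C)c1[C@@H](O[Si](C)(C)C(C)(C)C)C[C@@](C)(OCOCC[Si](C)(C)C)CO | intermediate
24 | (4R,8S,10R)-C1 aldehyde of 23 | C=C[C@@](O)(C)Cc1occ(CO[Si](c2ccccc2)(c2ccccc2)C(C)(C)C)c1[C@@H](O[Si](C)(C)C(C)(C)C)C[C@@](C)(OCOCC[Si](C)(C)C)C=O | intermediate
25 | (1R,4R,8S,10R)-diene diol: vinyl carbinols at C1 and C4 | C=C[C@@](O)(C)Cc1occ(CO[Si](c2ccccc2)(c2ccccc2)C(C)(C)C)c1[C@@H](O[Si](C)(C)C(C)(C)C)C[C@@](C)(OCOCC[Si](C)(C)C)[C@@H](C=C)O | intermediate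
26 | dichlorodiisopropylsilane | CC(C)[Si](Cl)(Cl)C(C)C | starting material
27 | C1 chlorodiisopropylsilyl ether of 25 | C=C[C@@](O)(C)Cc1occ(CO[Si](c2ccccc2)(c2ccccc2)C(C)(C)C)c1[C@@H](O[Si](C)(C)C(C)(C)C)C[C@@](C)(OCOCC[Si](C)(C)C)[C@@H](C=C)O[Si](Cl)(C(C)C)C(C)C | intermediate (not isolated)
28 | (1R,4R,8S,10R)-eleven-membered diisopropylsilaketal diene fused to the furan | CC(C)(C)[Si](C)(C)O[C@H]1C[C@@](C)(OCOCC[Si](C)(C)C)[C@@H](C=C)O[Si](C(C)C)(C(C)C)O[C@@](C)(C=C)Cc2occ(CO[Si](c3ccccc3)(c3ccccc3)C(C)(C)C)c21 | intermediate
29 | (1R,2Z,4R,8S,10R)-silaketal-bridged cyclodecene | CC(C)(C)[Si](C)(C)O[C@H]1C[C@@](C)(OCOCC[Si](C)(C)C)[C@H]2/C=C\[C@](C)(O[Si](C(C)C)(C(C)C)O2)Cc3occ(CO[Si](c4ccccc4)(c4ccccc4)C(C)(C)C)c31 | intermediate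
30 | (1R,4S,8S,10R)-silaketal-bridged cyclodecane | CC(C)(C)[Si](C)(C)O[C@H]1C[C@@](C)(OCOCC[Si](C)(C)C)[C@H]2CC[C@](C)(O[Si](C(C)C)(C(C)C)O2)Cc3occ(CO[Si](c4ccccc4)(c4ccccc4)C(C)(C)C)c31 | intermediate
31 | (1R,4S,8S,10R)-1,4-diol | CC(C)(C)[Si](C)(C)O[C@H]1C[C@@](C)(OCOCC[Si](C)(C)C)[C@H](O)CC[C@](C)(O)Cc2occ(CO[Si](c3ccccc3)(c3ccccc3)C(C)(C)C)c21 | intermediate
32 | (1R,4S,8S,10R)-C1 mesylate of 31 | CC(C)(C)[Si](C)(C)O[C@H]1C[C@@](C)(OCOCC[Si](C)(C)C)[C@H](OS(C)(=O)=O)CC[C@](C)(O)Cc2occ(CO[Si](c3ccccc3)(c3ccccc3)C(C)(C)C)c21 | intermediate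
33 | (1S,4S,8S,10R)-1,4-epoxy furanogermacrane with C8 OTBS, C10 OSEM, C13 OTBDPS | CC(C)(C)[Si](C)(C)O[C@H]1C[C@@](C)(OCOCC[Si](C)(C)C)[C@@H]2CC[C@@](C)(Cc3occ(CO[Si](c4ccccc4)(c4ccccc4)C(C)(C)C)c31)O2 | intermediate
34 | (1S,4S,8S,10R)-8,10,13-triol | O[C@H]1C[C@@](C)(O)[C@@H]2CC[C@@](C)(Cc3occ(CO)c31)O2 | intermediate
35 | (1S,4S,8S,10R)-13-acetate of 34 | O[C@H]1C[C@@](C)(O)[C@@H]2CC[C@@](C)(Cc3occ(COC(C)=O)c31)O2 | intermediate
36 | (1S,4S,8S,10R)-8-angelate 13-acetate (furan) | C/C=C(/C)C(=O)O[C@H]1C[C@@](C)(O)[C@@H]2CC[C@@](C)(Cc3occ(COC(C)=O)c31)O2 | intermediate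
37 | furan 6,12-endoperoxide of 36 | C/C=C(/C)C(=O)O[C@H]1C[C@@](C)(O)[C@@H]2CC[C@@](C)(CC34OOC(O3)C(COC(C)=O)=C41)O2 | intermediate (not isolated)
38 | (1S,4S,8S,10R)-6-hydroxybutenolide (C6 epimers) | C/C=C(/C)C(=O)O[C@H]1C[C@@](C)(O)[C@@H]2CC[C@@](C)(CC3(O)OC(=O)C(COC(C)=O)=C31)O2 | intermediate
39 | C6 mesylate of 38 | C/C=C(/C)C(=O)O[C@H]1C[C@@](C)(O)[C@@H]2CC[C@@](C)(CC3(OS(C)(=O)=O)OC(=O)C(COC(C)=O)=C31)O2 | intermediate (not isolated)
40 | CNP0162854.1, (1S,4S,5E,8S,10R) | C/C=C(/C)C(=O)O[C@H]1C[C@@](C)(O)[C@@H]2CC[C@@](C)(/C=C3/OC(=O)C(COC(C)=O)=C31)O2 | target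

## Step count and least certain steps

Total: 29 steps (19 before the key step, the key step, 9 after). The longest linear sequence is 23 steps, from 1 (steps 1, 2, 4 to 7, 13 to 29).

**Step 20 (key step).** The ruthenium carbene may load slowly onto both vinyl groups, each of which sits on an oxygenated carbon next to a quaternary centre, so that catalyst decay and intermolecular metathesis overtake the transannular closure. The fallback is a relay ring-closing metathesis. It sets out from aldehyde 24, to which (E)-CH2=CHCH2OCH2CH=CHMgBr is added under the chelation control of step 18 to give the relay diene diol F1. Silaketal formation as in step 19 gives the relay silaketal F2. The catalyst then loads at the unhindered terminal allyl ether, expels 2,5-dihydrofuran and is thereby delivered to C2, from where it closes onto the C4 vinyl group. The route is rejoined at 29.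

**Step 19.** Intermolecular Si–O bond formation (dimers, oligomers) or hydrolysis of the chlorosilane may win before the hindered tertiary alkoxide reaches silicon across an eleven-membered ring. The fallback sets out from 25, which is silylated at the C1 hydroxyl with iPr2SiHCl and imidazole to the stable, purifiable C1 diisopropylsilyl (Si–H) ether F3. The ring is then closed at high dilution by base-catalysed dehydrogenative Si–O coupling with the C4 hydroxyl (catalytic KH, THF), with loss of dihydrogen. The route is rejoined at 28.

**Step 24.** Backside attack at the neopentyl-type C1 may be slow, so that elimination towards C2 or participation of the acetal oxygen competes. The fallback closes the ether while the C2=C3 alkene is still present, where C1 is allylic and held near the C4 oxygen. It sets out from 29: buffered HF·pyridine gives the (2Z)-ene-1,4-diol F4, mesylation at C1 gives the allylic mesylate F5, and treatment with KN(SiMe3)2 gives the 2,5-dihydrofuran-bridged ether F6 with inversion at C1. Diimide reduction of F6 rejoins the route at 33.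

**Step 18.** Facial selectivity may be poor, because the chelate differentiates only a methyl group from a CH2 chain on the quaternary C10. The fallback replaces substrate control by reagent control. It sets out from 24: addition of LiC≡CSiMe3 gives the C1 silylethynyl carbinol F7 as a mixture of epimers, Dess–Martin oxidation gives the ynone F8, and transfer hydrogenation with RuCl[(S,S)-TsDPEN](p-cymene) in i-PrOH should give the (1R)-propargylic alcohol F9. K2CO3 in MeOH gives the terminal alkyne F10, and semi-hydrogenation over Pd on CaCO3 poisoned with Pb(OAc)2 and quinoline rejoins the route at 25.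

**Step 13.** The di-ortho-substituted furyllithium may deprotonate the amide at C9 instead of adding, with loss of the β-acetal oxygen. The fallback uses a smaller and more reactive electrophile. It sets out from 18, which i-Bu2AlH reduces to the (3R)-aldehyde F11. Addition of 19 gives the C8 carbinol F12 as a mixture of epimers, and Dess–Martin oxidation rejoins the route at 20.

**Step 14.** Facial selectivity may be eroded, because the small substituent is a neopentyl-type methylene with Lewis-basic oxygens. The fallback is separation and recycling in place of reagent control. It sets out from 20, which NaBH4 reduces without selectivity. The C8 epimers are diastereomers and can be separated by chromatography, and the (8R)-alcohol F13 is returned to 20 by Dess–Martin oxidation. The route is rejoined at 21.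

## Further compounds

F1 | step 20 | (1R,4R,8S,10R)-relay diene diol: as 25 with (E)-3-(allyloxy)prop-1-enyl on C1 | C=C[C@@](O)(C)Cc1occ(CO[Si](c2ccccc2)(c2ccccc2)C(C)(C)C)c1[C@@H](O[Si](C)(C)C(C)(C)C)C[C@@](C)(OCOCC[Si](C)(C)C)[C@@H](/C=C/COCC=C)O
F2 | step 20 | relay silaketal: as 28 with (E)-3-(allyloxy)prop-1-enyl on C1 | CC(C)(C)[Si](C)(C)O[C@H]1C[C@@](C)(OCOCC[Si](C)(C)C)[C@@H](/C=C/COCC=C)O[Si](C(C)C)(C(C)C)O[C@@](C)(C=C)Cc2occ(CO[Si](c3ccccc3)(c3ccccc3)C(C)(C)C)c21
F3 | step 19 | C1 diisopropylsilyl (Si–H) ether of 25 | C=C[C@@](O)(C)Cc1occ(CO[Si](c2ccccc2)(c2ccccc2)C(C)(C)C)c1[C@@H](O[Si](C)(C)C(C)(C)C)C[C@@](C)(OCOCC[Si](C)(C)C)[C@@H](C=C)O[SiH](C(C)C)C(C)C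
F4 | step 24 | (1R,2Z,4R,8S,10R)-ene-1,4-diol | CC(C)(C)[Si](C)(C)O[C@H]1C[C@@](C)(OCOCC[Si](C)(C)C)[C@H](O)/C=C\[C@](C)(O)Cc2occ(CO[Si](c3ccccc3)(c3ccccc3)C(C)(C)C)c21
F5 | step 24 | C1 allylic mesylate of F4 | CC(C)(C)[Si](C)(C)O[C@H]1C[C@@](C)(OCOCC[Si](C)(C)C)[C@H](OS(C)(=O)=O)/C=C\[C@](C)(O)Cc2occ(CO[Si](c3ccccc3)(c3ccccc3)C(C)(C)C)c21
F6 | step 24 | (1S,4R,8S,10R)-2,5-dihydrofuran-bridged ether (2,3-dehydro-33) | CC(C)(C)[Si](C)(C)O[C@H]1C[C@@](C)(OCOCC[Si](C)(C)C)[C@@H]2C=C[C@@](C)(Cc3occ(CO[Si](c4ccccc4)(c4ccccc4)C(C)(C)C)c31)O2
F7 | step 18 | C1 (trimethylsilyl)ethynyl carbinol, C1 epimers | C=C[C@@](O)(C)Cc1occ(CO[Si](c2ccccc2)(c2ccccc2)C(C)(C)C)c1[C@@H](O[Si](C)(C)C(C)(C)C)C[C@@](C)(OCOCC[Si](C)(C)C)C(O)C#C[Si](C)(C)C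
F8 | step 18 | C1 (trimethylsilyl)ethynyl ketone | C=C[C@@](O)(C)Cc1occ(CO[Si](c2ccccc2)(c2ccccc2)C(C)(C)C)c1[C@@H](O[Si](C)(C)C(C)(C)C)C[C@@](C)(OCOCC[Si](C)(C)C)C(=O)C#C[Si](C)(C)C
F9 | step 18 | (1R)-(trimethylsilyl)ethynyl carbinol | C=C[C@@](O)(C)Cc1occ(CO[Si](c2ccccc2)(c2ccccc2)C(C)(C)C)c1[C@@H](O[Si](C)(C)C(C)(C)C)C[C@@](C)(OCOCC[Si](C)(C)C)[C@@H](C#C[Si](C)(C)C)O
F10 | step 18 | (1R)-ethynyl carbinol | C=C[C@@](O)(C)Cc1occ(CO[Si](c2ccccc2)(c2ccccc2)C(C)(C)C)c1[C@@H](O[Si](C)(C)C(C)(C)C)C[C@@](C)(OCOCC[Si](C)(C)C)[C@@H](C#C)O
F11 | step 13 | (3R)-3-methyl-4-(triethylsilyloxy)-3-(SEM-oxy)butanal | O=CC[C@@](C)(OCOCC[Si](C)(C)C)CO[Si](CC)(CC)CC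
F12 | step 13 | C8 carbinol, C8 epimers (21 and F13) | C=C[C@@](O[Si](C)(C)C)(C)Cc1occ(CO[Si](c2ccccc2)(c2ccccc2)C(C)(C)C)c1C(O)C[C@@](C)(OCOCC[Si](C)(C)C)CO[Si](CC)(CC)CC
F13 | step 14 | (4R,8R,10R)-C8 alcohol, the C8 epimer of 21 | C=C[C@@](O[Si](C)(C)C)(C)Cc1occ(CO[Si](c2ccccc2)(c2ccccc2)C(C)(C)C)c1[C@H](O)C[C@@](C)(OCOCC[Si](C)(C)C)CO[Si](CC)(CC)CC
A1 | alternative 1 | trans-tetrahydrofuran with quaternary C4, C5 carbinol, acetonide on the C10 and C9 oxygens and pivalate on the C6 oxygen | CC1(C)OC[C@@](C)(O1)[C@@H]2CC[C@@](C)([C@@H](O)COC(=O)C(C)(C)C)O2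
A2 | alternative 2 | (E)-cyclodec-5-enone with C8 dimethylphenylsilyl group and C4 triethylsilyl ether | C[Si](C)(c1ccccc1)[C@H]2C/C(C)=C/CC[C@@](C)(CC(=O)C2)O[Si](CC)(CC)CC
A3 | alternative 3 | ten-membered carbocycle with 1,4-ether bridge, free C8 alcohol, C6 OTBS, C10 OTES and C11 exocyclic methylene with CH2OTBS | O[C@H]1C[C@@](C)(O[Si](CC)(CC)CC)[C@@H]2CC[C@@](C)(C[C@H](O[Si](C)(C)C(C)(C)C)[C@@H]1C(=C)CO[Si](C)(C)C(C)(C)C)O2
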